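## Retrosynthetic overview

1. Target 25 ⇐ acetonide 24 ⇐ alcohol 21 + angelic acid; the C8 ester goes on last, with O9/O14 held as one acetonide.
2. The ten-membered carbocycle and the trans γ-lactone come from one C6–C7 bond: CrCl2-mediated intramolecular 2-(methoxycarbonyl)allylation of Z-enal 17. The carbocycle closes first and the lactone closes in the same pot.
3. The allyl unit ⇐ Wittig olefination of lactol 10 with the stannylated ylide 14.
4. C8/C9 ⇐ D-proline cross-aldol of aldehyde 8 onto Z-enal 7; this is the only enantio-determining step, and C6/C7 are relayed from C8.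
5. Z-enal 7 ⇐ neryl acetate (4Z alkene carried from nerol; the 1(10) alkene geometry is set by Baylis–Hillman / SN2' bromination).

Assumption: neryl acetate, methyl acrylate, (4-methoxybenzyloxy)acetaldehyde, methyl (triphenylphosphoranylidene)acetate, tributyl(iodomethyl)stannane and angelic acid are bought; germacrane numbering (C1–C15) is used for positions.

## Route

Step 1
Reactants: 1 neryl acetate
Product: 2 (4Z)-6-acetoxy-4-methylhex-4-enal
Conditions: O3 (1.0 equiv), pyridine (3 equiv), CH2Cl2, −78 °C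
Reagents that add atoms: ozone, [O-][O+]=O
Why: Regioselective ozonolysis: the isolated 6,7-alkene is more electron-rich than the acetate-deactivated allylic alkene, and pyridine converts the carbonyl oxide directly to the aldehyde; no stereocentre is formed.

Step 2
Reactants: 2 (4Z)-6-acetoxy-4-methylhex-4-enal; 3 methyl acrylate
Product: 4 methyl 2-[(4Z)-6-acetoxy-1-hydroxy-4-methylhex-4-enyl]prop-2-enoate (racemic carbinol)
Conditions: DABCO (1 equiv), neat 3 (4 equiv), 23 °C, 4 d
Reagents that add atoms: none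
Why: Morita–Baylis–Hillman reaction of an aliphatic aldehyde; the racemic carbinol is not a target centre and is erased in step 3.

Step 3
Reactants: 4 methyl 2-[(4Z)-6-acetoxy-1-hydroxy-4-methylhex-4-enyl]prop-2-enoate
Product: 5 methyl (2Z,6Z)-8-acetoxy-2-(bromomethyl)-6-methylocta-2,6-dienoate
Conditions: PBr3 (0.5 equiv), Et2O, 0 °C
Reagents that add atoms: phosphorus tribromide, BrP(Br)Br
Why: SN2' bromination of a Baylis–Hillman adduct gives the (Z)-2-(bromomethyl)enoate with the ester trans to the chain, which fixes the future C1=C10 geometry (C9 cis to C2, C14 trans).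

Step 4
Reactants: 5 methyl (2Z,6Z)-8-acetoxy-2-(bromomethyl)-6-methylocta-2,6-dienoate
Product: 6 (2Z,6Z)-2-(bromomethyl)-6-methylocta-2,6-diene-1,8-diol
Conditions: i-Bu2AlH (5 equiv), CH2Cl2, −78 to −20 °C; Rochelle salt work-up
Reagents that add atoms: none
Why: Hydride reduction of the methyl ester and the acetate at low temperature, where the allylic bromide and the alkene geometry are untouched.

Step 5
Reactants: 6 (2Z,6Z)-2-(bromomethyl)-6-methylocta-2,6-diene-1,8-diol
Product: 7 (2Z,6Z)-8-hydroxy-2-(hydroxymethyl)-6-methylocta-2,6-dienal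
Conditions: N-methylmorpholine N-oxide (4 equiv), 4 Å MS, MeCN, 0 to 23 °C
Reagents that add atoms: N-methylmorpholine N-oxide, C[N+]1([O-])CCOCC1
Why: Ganem-type N-oxide oxidation (SN2 at the primary allylic bromide, then elimination) gives the enal with the formyl group cis to the chain; the free hydroxyls are tolerated.

Step 6
Reactants: 7 (2Z,6Z)-8-hydroxy-2-(hydroxymethyl)-6-methylocta-2,6-dienal; 8 (4-methoxybenzyloxy)acetaldehyde
Product: 10 lactol (3R,4R,5Z)-5-[(4Z)-6-hydroxy-4-methylhex-4-enylidene]-3-(4-methoxybenzyloxy)oxane-2,4-diol (both anomers), via open-chain aldol aldehyde 9 (not isolated)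
Conditions: D-proline (30 mol %), DMF, 4 °C; 8 (2.5 equiv) added over 36 h
Reagents that add atoms: none
Why: Proposed new method: an enamine cross-aldol onto an α-branched (Z)-2-(hydroxymethyl)enal acceptor, in which the anti-enamine of 8 attacks the C9 formyl group of 7 through the Houk–List hydrogen-bonded transition state (D-proline gives the anti 8,9-diol, 2R,3R in 9, which is 8S,9R in the target), 7 cannot form an enamine and is a poor iminium partner so it acts only as the electrophile, slow addition of 8 limits its self-aldol, and the C14 hydroxyl traps the product as six-membered lactol 10 so that retro-aldol and further aldol are shut off; the closest known reaction is the proline-catalysed anti-selective cross-aldol of α-oxyaldehyde donors with non-enolisable aldehyde acceptors.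

Step 7
Reactants: 11 methyl (triphenyl-λ5-phosphanylidene)acetate; 12 tributyl(iodomethyl)stannane
Product: 14 methyl 3-(tributylstannyl)-2-(triphenyl-λ5-phosphanylidene)propanoate, via phosphonium iodide 13 (not isolated)
Conditions: 11 (2.0 equiv), 12 (1.0 equiv), toluene, 40 °C
Reagents that add atoms: none
Why: C-alkylation of a stabilised ylide by a reactive primary iodide followed by transylidation (the second equivalent of 11 deprotonates salt 13 at once).

Step 8
Reactants: 10 lactol; 14 methyl 3-(tributylstannyl)-2-(triphenyl-λ5-phosphanylidene)propanoate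
Product: 15 methyl (2Z,4S,5R,6Z,10Z)-5,12-dihydroxy-6-(hydroxymethyl)-4-(4-methoxybenzyloxy)-10-methyl-2-[(tributylstannyl)methyl]dodeca-2,6,10-trienoate (ester trans to C4)
Conditions: 14 (1.5 equiv), PhCO2H (10 mol %), toluene, 80 °C
Reagents that add atoms: none
Why: Wittig olefination of a lactol through its open-chain aldehyde; the stabilised ylide gives the enoate with the ester trans to C8 under neutral conditions that do not epimerise C8.

Step 9
Reactants: 15 allylstannane triol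
Product: 16 methyl (2Z,4S)-4-{(4R,5Z)-5-[(4Z)-6-hydroxy-4-methylhex-4-enylidene]-2,2-dimethyl-1,3-dioxan-4-yl}-4-(4-methoxybenzyloxy)-2-[(tributylstannyl)methyl]but-2-enoate
Conditions: Me2C(OMe)2, PPTS (5 mol %), CH2Cl2, 23 °C; aq. NaHCO3
Reagents that add atoms: 2,2-dimethoxypropane, COC(C)(C)OC
Why: Acetonide formation on the only 1,3-diol (O9/O14, six-membered dioxane); O8 is blocked as the PMB ether and the lone C6 hydroxyl is recovered on work-up.

Step 10
Reactants: 16 acetonide alcohol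
Product: 17 methyl (2Z,4S)-4-{(4R,5Z)-2,2-dimethyl-5-[(4Z)-4-methyl-6-oxohex-4-enylidene]-1,3-dioxan-4-yl}-4-(4-methoxybenzyloxy)-2-[(tributylstannyl)methyl]but-2-enoate
Conditions: MnO2 (20 equiv), CH2Cl2, 23 °C
Reagents that add atoms: none
Why: Chemoselective MnO2 oxidation of the primary allylic alcohol to the (Z)-enal, as for nerol to neral, without Z/E isomerisation.

Step 11
Reactants: 17 stannyl enal
Product: 20 (6R,7S,8S,9R)-9,14-(isopropylidenedioxy)-8-(4-methoxybenzyloxy)germacra-1(10)Z,4Z,11(13)-trien-12,6-olide, via allylic iodide 18 (not isolated), via hydroxy ester 19 (not isolated)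
Conditions: I2 (1.0 equiv), THF, −78 °C; then added over 12 h to CrCl2 (10 equiv), THF (2 mM), 23 °C
Reagents that add atoms: none
Why: Nozaki–Hiyama–Kishi-type (Barbier) 2-(alkoxycarbonyl)allylation: SE2' iododestannylation gives iodide 18, CrCl2 converts it to an allylchromium that adds γ-selectively to the C6 aldehyde through a chair transition state with C8 equatorial (anti addition, hence the trans 6,7-lactone), C7 is attacked anti to C9 in the A(1,3)-minimised conformer with the C8–O bond outside (hence 7S next to 8S), and the chromium alkoxide of 19 lactonises onto the ester; the non-acidic medium avoids ene cyclisation of the citral-like enal.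

Step 12
Reactants: 20 PMB-protected macrolactone
Product: 21 (6R,7R,8S,9R)-8-hydroxy-9,14-(isopropylidenedioxy)germacra-1(10)Z,4Z,11(13)-trien-12,6-olide
Conditions: DDQ (1.5 equiv), CH2Cl2/pH 7 phosphate buffer (10:1), 0 °C
Reagents that add atoms: none
Why: Oxidative cleavage of the PMB ether by DDQ; the acetonide, α-methylene lactone and both trisubstituted alkenes are inert under buffered conditions.

Step 13
Reactants: 21 C8 alcohol; 22 angelic acid
Product: 24 (6R,7S,8S,9R)-8-angeloyloxy-9,14-(isopropylidenedioxy)germacra-1(10)Z,4Z,11(13)-trien-12,6-olide, via mixed anhydride 23 (not isolated)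
Conditions: 22 (4 equiv), 2,4,6-Cl3C6H2COCl (4 equiv), Et3N, toluene, 23 °C; then 21, 80 °C
Reagents that add atoms: none
Why: Yamaguchi-type mixed-anhydride esterification of the only free hydroxyl, run without nucleophilic amine catalyst so that the angelate does not isomerise to the tiglate.

Step 14
Reactants: 24 angelate acetonide
Product: 25 (3aS,4S,5R,6Z,10Z,11aR)-5-hydroxy-6-(hydroxymethyl)-10-methyl-3-methylidene-2-oxo-2,3,3a,4,5,8,9,11a-octahydrocyclodeca[b]furan-4-yl (2Z)-2-methylbut-2-enoate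
Conditions: AcOH/H2O (4:1), 35 °C
Reagents that add atoms: none
Why: Mild acid hydrolysis of the 1,3-dioxane acetonide frees O9 and O14 without base, so the angelate does not migrate and the α-methylene lactone is untouched.

## Compound list

1 | neryl acetate, (2Z)-3,7-dimethylocta-2,6-dienyl acetate | CC(=O)OC/C=C(/C)CCC=C(C)C | starting material
2 | (4Z)-6-acetoxy-4-methylhex-4-enal | CC(=O)OC/C=C(/C)CCC=O | intermediate
3 | methyl acrylate | C=CC(=O)OC | starting material
4 | methyl 2-[(4Z)-6-acetoxy-1-hydroxy-4-methylhex-4-enyl]prop-2-enoate (racemic) | C=C(C(=O)OC)C(O)CC/C(C)=C\COC(C)=O | intermediate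
5 | methyl (2Z,6Z)-8-acetoxy-2-(bromomethyl)-6-methylocta-2,6-dienoate | COC(=O)/C(CBr)=C/CC/C(C)=C\COC(C)=O | intermediate
6 | (2Z,6Z)-2-(bromomethyl)-6-methylocta-2,6-diene-1,8-diol | OC/C(CBr)=C/CC/C(C)=C\CO | intermediate
7 | (2Z,6Z)-8-hydroxy-2-(hydroxymethyl)-6-methylocta-2,6-dienal | O=C/C(CO)=C\CC/C(C)=C\CO | intermediate
8 | (4-methoxybenzyloxy)acetaldehyde | COc1ccc(COCC=O)cc1 | starting material
9 | (2R,3R,4Z,8Z)-3,10-dihydroxy-4-(hydroxymethyl)-2-(4-methoxybenzyloxy)-8-methyldeca-4,8-dienal | OC/C=C(/C)CC/C=C(/CO)[C@@H](O)[C@@H](OCc1ccc(OC)cc1)C=O | intermediate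
10 | (3R,4R,5Z)-5-[(4Z)-6-hydroxy-4-methylhex-4-enylidene]-3-(4-methoxybenzyloxy)oxane-2,4-diol (anomers) | OC/C=C(/C)CC/C=C1/COC(O)[C@H](OCc2ccc(OC)cc2)[C@@H]1O | intermediate
11 | methyl (triphenyl-λ5-phosphanylidene)acetate | COC(=O)C=P(c1ccccc1)(c1ccccc1)c1ccccc1 | starting material
12 | tributyl(iodomethyl)stannane | CCCC[Sn](CCCC)(CCCC)CI | starting material
13 | [1-methoxy-1-oxo-3-(tributylstannyl)propan-2-yl]triphenylphosphonium iodide | COC(=O)C(C[Sn](CCCC)(CCCC)CCCC)[P+](c1ccccc1)(c1ccccc1)c1ccccc1.[I-] | intermediate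
14 | methyl 3-(tributylstannyl)-2-(triphenyl-λ5-phosphanylidene)propanoate | COC(=O)C(C[Sn](CCCC)(CCCC)CCCC)=P(c1ccccc1)(c1ccccc1)c1ccccc1 | intermediate
15 | methyl (2Z,4S,5R,6Z,10Z)-5,12-dihydroxy-6-(hydroxymethyl)-4-(4-methoxybenzyloxy)-10-methyl-2-[(tributylstannyl)methyl]dodeca-2,6,10-trienoate | OC/C=C(/C)CC/C=C(/CO)[C@@H](O)[C@@H](OCc1ccc(OC)cc1)/C=C(\C[Sn](CCCC)(CCCC)CCCC)C(=O)OC | intermediate
16 | methyl (2Z,4S)-4-{(4R,5Z)-5-[(4Z)-6-hydroxy-4-methylhex-4-enylidene]-2,2-dimethyl-1,3-dioxan-4-yl}-4-(4-methoxybenzyloxy)-2-[(tributylstannyl)methyl]but-2-enoate | OC/C=C(/C)CC/C=C1/COC(C)(C)O[C@H]1[C@@H](OCc2ccc(OC)cc2)/C=C(\C[Sn](CCCC)(CCCC)CCCC)C(=O)OC | intermediate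
17 | methyl (2Z,4S)-4-{(4R,5Z)-2,2-dimethyl-5-[(4Z)-4-methyl-6-oxohex-4-enylidene]-1,3-dioxan-4-yl}-4-(4-methoxybenzyloxy)-2-[(tributylstannyl)methyl]but-2-enoate | O=C/C=C(/C)CC/C=C1/COC(C)(C)O[C@H]1[C@@H](OCc2ccc(OC)cc2)/C=C(\C[Sn](CCCC)(CCCC)CCCC)C(=O)OC | intermediate
18 | methyl (4R)-4-{(4R,5Z)-2,2-dimethyl-5-[(4Z)-4-methyl-6-oxohex-4-enylidene]-1,3-dioxan-4-yl}-3-iodo-4-(4-methoxybenzyloxy)-2-methylidenebutanoate (C3 epimers) | O=C/C=C(/C)CC/C=C1/COC(C)(C)O[C@H]1[C@@H](OCc2ccc(OC)cc2)C(I)C(=C)C(=O)OC | intermediate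
19 | methyl (6R,7S,8S,9R)-6-hydroxy-9,14-(isopropylidenedioxy)-8-(4-methoxybenzyloxy)germacra-1(10)Z,4Z,11(13)-trien-12-oate | C=C(C(=O)OC)[C@H]1[C@H](O)/C=C(/C)CC/C=C2/COC(C)(C)O[C@H]2[C@H]1OCc3ccc(OC)cc3 | intermediate
20 | (6R,7S,8S,9R)-9,14-(isopropylidenedioxy)-8-(4-methoxybenzyloxy)germacra-1(10)Z,4Z,11(13)-trien-12,6-olide | C=C1C(=O)O[C@@H]2/C=C(/C)CC/C=C3/COC(C)(C)O[C@H]3[C@@H](OCc4ccc(OC)cc4)[C@@H]12 | intermediate
21 | (6R,7R,8S,9R)-8-hydroxy-9,14-(isopropylidenedioxy)germacra-1(10)Z,4Z,11(13)-trien-12,6-olide | C=C1C(=O)O[C@@H]2/C=C(/C)CC/C=C3/COC(C)(C)O[C@H]3[C@@H](O)[C@@H]12 | intermediate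
22 | angelic acid, (2Z)-2-methylbut-2-enoic acid | C/C=C(/C)C(=O)O | starting material
23 | (2Z)-2-methylbut-2-enoic 2,4,6-trichlorobenzoic anhydride | C/C=C(/C)C(=O)OC(=O)c1c(Cl)cc(Cl)cc1Cl | intermediate
24 | (6R,7S,8S,9R)-8-angeloyloxy-9,14-(isopropylidenedioxy)germacra-1(10)Z,4Z,11(13)-trien-12,6-olide | C=C1C(=O)O[C@@H]2/C=C(/C)CC/C=C3/COC(C)(C)O[C@H]3[C@@H](OC(=O)/C(C)=C\C)[C@@H]12 | intermediate
25 | (3aS,4S,5R,6Z,10Z,11aR)-5-hydroxy-6-(hydroxymethyl)-10-methyl-3-methylidene-2-oxo-2,3,3a,4,5,8,9,11a-octahydrocyclodeca[b]furan-4-yl (2Z)-2-methylbut-2-enoate | C=C1C(=O)O[C@@H]2/C=C(/C)CC/C=C(/CO)[C@@H](O)[C@@H](OC(=O)/C(C)=C\C)[C@@H]12 | target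

## Step count and risks

Total step count: 14. Longest linear sequence: 13 (steps 1–6 and 8–14); step 7 is the one-step side branch to ylide 14.

The three steps most likely to fail are 6, 8 and 11.

Step 6 (the proposed new aldol). The risks are self-aldol of 8 outrunning attack on the conjugated acceptor, and Z-to-E drift of 7 under amine catalysis. The fallback uses known chemistry, sets out from 7 and comes back at 10. Enal 7 is silylated (Et3SiCl, imidazole) to (2Z,6Z)-6-methyl-8-(triethylsilyloxy)-2-[(triethylsilyloxy)methyl]octa-2,6-dienal F1. Commercial (4-methoxybenzyloxy)acetic acid is converted (EtSH, DCC) to S-ethyl (4-methoxybenzyloxy)thioacetate F2 and then (LiN(i-Pr)2, Me3SiCl) to (Z)-1-(ethylsulfanyl)-2-(4-methoxybenzyloxy)-1-(trimethylsilyloxy)ethene F3. An anti-selective Mukaiyama aldol of F3 with F1, catalysed by Sn(OTf)2 (divalent tin) and a chiral 2-(aminomethyl)pyrrolidine diamine, gives S-ethyl (2R,3R,4Z,8Z)-3-hydroxy-2-(4-methoxybenzyloxy)-8-methyl-10-(triethylsilyloxy)-4-[(triethylsilyloxy)methyl]deca-4,8-dienethioate F4. Reduction with i-Bu2AlH at −78 °C gives (2R,3R,4Z,8Z)-3-hydroxy-2-(4-methoxybenzyloxy)-8-methyl-10-(triethylsilyloxy)-4-[(triethylsilyloxy)methyl]deca-4,8-dienal F5, and AcOH/THF/H2O desilylation closes it to lactol 10.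

Step 8 (Wittig on the lactol). The risks are the low open-chain content of 10, a hindered ylide, and oxa-Michael closure of the liberated C14 hydroxyl onto the new enoate. The fallback avoids the lactol altogether; it sets out from 7 and comes back at 15. Enal 7 is converted to the bis(triethylsilyl) ether F1, and the D-proline aldol with 8 then gives the open-chain aldehyde (2R,3R,4Z,8Z)-3-hydroxy-2-(4-methoxybenzyloxy)-8-methyl-10-(triethylsilyloxy)-4-[(triethylsilyloxy)methyl]deca-4,8-dienal F5, which cannot lactolise. F5 is olefinated with 14 at 23 °C to methyl (2Z,4S,5R,6Z,10Z)-5-hydroxy-4-(4-methoxybenzyloxy)-10-methyl-12-(triethylsilyloxy)-6-[(triethylsilyloxy)methyl]-2-[(tributylstannyl)methyl]dodeca-2,6,10-trienoate F6, and AcOH/THF/H2O desilylation gives 15.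

Step 11 (macrocyclisation). The risks are oligomerisation, 1,4-elimination of the C8 oxygen from the allylmetal, and the wrong C6/C7 diastereomer. The fallback changes the control element from a non-chelated organochromium chair to a hydroxyl-chelated aqueous indium Barbier closure; it sets out from 17 and comes back at 21. Iodide 18 is isolated after the I2 step and its PMB group is removed with DDQ to give methyl (4R)-4-{(4R,5Z)-2,2-dimethyl-5-[(4Z)-4-methyl-6-oxohex-4-enylidene]-1,3-dioxan-4-yl}-4-hydroxy-3-iodo-2-methylidenebutanoate F7. Indium powder in THF/H2O at high dilution, with the free C8 hydroxyl chelating the allylindium, gives methyl (6R,7S,8S,9R)-6,8-dihydroxy-9,14-(isopropylidenedioxy)germacra-1(10)Z,4Z,11(13)-trien-12-oate F8, whose newly formed O6 indium alkoxide lactonises in the flask to 21.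

## Further compounds

F1 | step 6 | (2Z,6Z)-6-methyl-8-(triethylsilyloxy)-2-[(triethylsilyloxy)methyl]octa-2,6-dienal | O=C/C(CO[Si](CC)(CC)CC)=C\CC/C(C)=C\CO[Si](CC)(CC)CC
F2 | step 6 | S-ethyl (4-methoxybenzyloxy)thioacetate | CCSC(=O)COCc1ccc(OC)cc1
F3 | step 6 | (Z)-1-(ethylsulfanyl)-2-(4-methoxybenzyloxy)-1-(trimethylsilyloxy)ethene | CCS/C(O[Si](C)(C)C)=C\OCc1ccc(OC)cc1
F4 | step 6 | S-ethyl (2R,3R,4Z,8Z)-3-hydroxy-2-(4-methoxybenzyloxy)-8-methyl-10-(triethylsilyloxy)-4-[(triethylsilyloxy)methyl]deca-4,8-dienethioate | CC[Si](CC)(CC)OC/C=C(/C)CC/C=C(/CO[Si](CC)(CC)CC)[C@@H](O)[C@@H](OCc1ccc(OC)cc1)C(=O)SCC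
F5 | step 6 | (2R,3R,4Z,8Z)-3-hydroxy-2-(4-methoxybenzyloxy)-8-methyl-10-(triethylsilyloxy)-4-[(triethylsilyloxy)methyl]deca-4,8-dienal | CC[Si](CC)(CC)OC/C=C(/C)CC/C=C(/CO[Si](CC)(CC)CC)[C@@H](O)[C@@H](OCc1ccc(OC)cc1)C=O
F6 | step 8 | methyl (2Z,4S,5R,6Z,10Z)-5-hydroxy-4-(4-methoxybenzyloxy)-10-methyl-12-(triethylsilyloxy)-6-[(triethylsilyloxy)methyl]-2-[(tributylstannyl)methyl]dodeca-2,6,10-trienoate | CC[Si](CC)(CC)OC/C=C(/C)CC/C=C(/CO[Si](CC)(CC)CC)[C@@H](O)[C@@H](OCc1ccc(OC)cc1)/C=C(\C[Sn](CCCC)(CCCC)CCCC)C(=O)OC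
F7 | step 11 | methyl (4R)-4-{(4R,5Z)-2,2-dimethyl-5-[(4Z)-4-methyl-6-oxohex-4-enylidene]-1,3-dioxan-4-yl}-4-hydroxy-3-iodo-2-methylidenebutanoate (C3 epimers) | O=C/C=C(/C)CC/C=C1/COC(C)(C)O[C@H]1[C@@H](O)C(I)C(=C)C(=O)OC
F8 | step 11 | methyl (6R,7S,8S,9R)-6,8-dihydroxy-9,14-(isopropylidenedioxy)germacra-1(10)Z,4Z,11(13)-trien-12-oate | C=C(C(=O)OC)[C@H]1[C@H](O)/C=C(/C)CC/C=C2/COC(C)(C)O[C@H]2[C@H]1O
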